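(All constants are made up; the result is computed.)

At early times this flask holds its catalyst as precatalyst, and it loses starting material to the dormant form with no catalyst needed.

starting material 0.70 M; reagent 0.420 M; precatalyst 3.5 mM

    reagent + catalyst intermediate A ⇌ catalyst intermediate B (K1 = 1.8 M⁻¹, k1 = 0.25 M⁻¹ s⁻¹)
    catalyst intermediate C → free catalyst + product (k2 = 0.036 s⁻¹)
    precatalyst → free catalyst (k3 = 0.0026 s⁻¹)
    starting material + free catalyst → catalyst intermediate A (k4 = 0.18 M⁻¹ s⁻¹)
    starting material ⇌ dormant form (K5 = 1.3, k5 = 3.2 × 10⁻⁴ s⁻¹)
    catalyst intermediate B → by-product + catalyst intermediate C (k6 = 0.093 s⁻¹)

* the form that holds most of the catalyst when 10% of the starting material are converted (catalyst intermediate A / catalyst intermediate B / precatalyst / catalyst intermediate C / free catalyst)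
* its share of the catalyst then
* factor on the rate of making product when 10% of the starting material are converted if precatalyst is charged twice over
* factor on the rate when 10% of the starting material are converted if precatalyst is charged at 20 mM instead

1. My zero is plain proportion: the rate follows the catalyst charged, so a double charge gives a factor 2. I reckon the departure from that.
2. I start with the clock. The leak into the dormant form, its return counted, takes 344 s to reach 10%.
3. Precatalyst halves every 267 s, so at that time a fraction 40.9% of it remains.
4. The weak link is that first clock, which counts no turnover. One round of a working catalyst takes 70.2 s, the waits at the four forms added at charged concentrations.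
5. By the time of that first clock, each catalyst charged has made 1.66 rounds. Each round takes up one starting material, so turnover removes 0.830% of the charge. That is less than the leak's part, but it moves the clock.
6. The leak now has to supply the remainder, which takes 313 s.
7. My carried quantity is the activated share, the fraction of the catalyst charged that has left precatalyst at the moment asked about: 55.6%. This is still the induction period, and 44.4% remains precatalyst.
8. Catalyst intermediate C has the longest wait in the round. It holds 39.6% of the working catalyst, which is 22.0% of the whole. That is less than precatalyst holds, so I name precatalyst.
9. With a double charge, turnover by that time takes 1.40% of the charge. The mark then comes at 291 s, and the activated share is 53.1%. Taking the working forms as split alike, the factor is 1.91.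

The forecast names precatalyst at 45% with factors 1.87 and 4.5, the first lower than my 1.91, and says “the extra turnover reaches 10% conversion sooner, when less has activated”.

The flask gives precatalyst at 44.3%, with factors 1.88 and 4.51. It reaches the mark at 313 s. For the flask charged at 20 mM, plain proportion gives 5.71. With the working forms split alike, the factor 4.51 reads as an activated share of 43.9% at that flask's mark, which puts the mark at about 222 s.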